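The leftover of the fed runs is our way in: what has gone in, less E and less Z, is J, and by 6.00 h it is 9.00% of the charge in ochre. E and dissolved X give Z and L reversibly, G crosses over to X, and E with Z gives J. Each J used up one Z, so we take L as Z plus half the leftover.

| flask | E | G | remark | time |
|---|---|---|---|---|
| grey | 0.013 M (fed, over 8.0 h) | 6.9 mM (held) | run made earlier |  |
| ochre | 0.030 M (fed, over 8.0 h) | 6.9 mM (held) | run made earlier |  |
| epsilon | 0.020 M | 6.9 mM | everything together at the start | 2.5 h |
| theta | 0.020 M (fed, over 8.0 h) | 6.9 mM (held) |  | 8.0 h |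

| run | time / h | Z / % | E / % |
|---|---|---|---|
| grey | 0.500 | 1.5 | 6.0 |
| grey | 1.00 | 2.2 | 10.4 |
| grey | 2.00 | 8.4 | 17.3 |
| grey | 3.00 | 11.7 | 25.8 |
| grey | 6.00 | 21.0 | 52.1 |
| ochre | 1.33 | 4.8 | 13.6 |
| ochre | 2.50 | 6.1 | 23.2 |
| ochre | 4.00 | 9.0 | 36.2 |
| ochre | 5.00 | 9.8 | 45.6 |
| ochre | 6.00 | 11.5 | 54.5 |

(readings scatter by 1 percentage point)

- the flask that ends with the higher amount of Z, in percent of the E charged, or "neither" when 2 percentage points or less lies between them (epsilon / theta / neither)
- final Z, as a percentage of the E charged, in epsilon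
- final Z, as a percentage of the E charged, in theta

- a species is counted by the E in it: one J counts as two
- at the start none of X is dissolved
- what may be going on: E + X <-> Z + L; L -> D; G <-> X; E + Z -> J
- percentages count the whole charge, also what has not yet gone in

The fastest rung is the first step, if it is a pre-equilibrium. Then the balance number B = Z·L/E should depend on X, not on E. At 6.00 h it reads 1.15 mM in grey and 1.01 mM in ochre, though ochre held more E. We keep the mean, 1.08 mM.

The next rung is X arriving, which takes hours. At 2.50 h ochre reads B = 0.558 mM, about half the later value, a reading with wide scatter. We set J aside and take L equal to Z, which puts our figures high.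

Then Z² = B·E, and we go round twice. Epsilon gives 3.34 mM, then with E reduced 3.05 mM, or 15.2%. Theta, holding the late B, gives 4.65 mM, then 4.07 mM, or 20.4%. Our gap of 5.1 percentage points exceeds the margin, so we say theta.

The forecast differs: 16.5% for epsilon, 18.5% for theta, so neither, with epsilon “perhaps less with the X lag”.

The flasks give 11.8% in epsilon and 17.1% in theta, so theta ends higher.

    E + X ⇌ Z + L (K = 0.240, k = 0.0903 M⁻¹ s⁻¹)
    L → D (k = 9.40 × 10⁻⁶ s⁻¹)
    G ⇌ X, rate k3*(csat - [X]) (kL = 8.91 × 10⁻⁵ s⁻¹)
    E + Z → J (k = 0.00275 M⁻¹ s⁻¹)

In epsilon the first step relaxes with a half-life of 0.0534 h, short against 2.5 h, and X stood at 0.00185 M, against 0.00464 M at the end of theta. Read back, B was 0.408 mM in epsilon, below the ochre reading, and 1.08 mM in theta, beside the late mean.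

In a neighbour flask, like epsilon but with 0.080 M of E, two rounds with the same B give 6.68 mM, then 6.40 mM, or 8.00%. The flask gives 2.61%, and its B stands at 0.129 mM.

(The data are simulated from invented constants, and the scatter is random.)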